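The 1,2-dioxine ring (O1–O2–C3–C4=C5–C6) is opened at its only alkene: ring-closing metathesis of an acyclic bis-allylic peroxide forms C4=C5 and the ring at once. The precursor is a (3S)-3-peroxyhex-4-enoate whose second peroxide oxygen carries the C6 ketal carbon (OMe, hexadecyl, vinyl) as an unselective epimer mixture. It comes in four steps from methoxyallene, 1-iodohexadecane, hydrogen peroxide and sorbaldehyde; C3 is set by iminium-catalysed peroxidation. The key step exploits the fact that C6 is an acid-labile peroxyketal (O1–C6–OMe) while C3 is configurationally fixed: acidic methanol added to the same flask should funnel both C6 epimers into the anomerically favoured (3S,6S) isomer.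

Key step: step 5

Remark: ring atoms are numbered O1, O2, C3 (bears CH2CO2Me), C4, C5, C6 (bears OMe and C16H33); the target is (3S,6S), with OMe and CH2CO2Me cis. Hydroperoxide 5 is used as the racemate.

Step 1
Reactants: 1 methoxyallene (1-methoxypropa-1,2-diene); 2 1-iodohexadecane
Product: 4 3-methoxynonadeca-1,2-diene, via 1-lithio-1-methoxyallene 3 (not isolated)
Conditions: n-BuLi, THF, −40 °C; then 2, −40 °C → rt
Reagents that add atoms: none
Why: Methoxyallene is deprotonated at the oxygen-bearing carbon and the allenyllithium is alkylated there by the primary iodide (SN2 alkylation of a lithiated alkoxyallene); no stereocentre is formed.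

Step 2
Reactants: 4 3-methoxynonadeca-1,2-diene
Product: 5 rac-3-hydroperoxy-3-methoxynonadec-1-ene
Conditions: H2O2 (anhydrous, in Et2O, 5 equiv), CSA (1 mol %), −20 → 0 °C; then aq. NaHCO3
Reagents that add atoms: hydrogen peroxide, OO
Why: Acid-catalysed perhydrolysis of an enol ether: protonation at the central allene carbon gives the methoxy-stabilised cation through which such allenes hydrolyse to vinyl ketones, and excess H2O2 should trap it at the oxygen-bearing carbon before it can rotate into allylic conjugation; the new centre is racemic, which is acceptable because step 5 equilibrates it.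

Step 3
Reactants: 5 rac-3-hydroperoxy-3-methoxynonadec-1-ene; 6 (2E,4E)-hexa-2,4-dienal (sorbaldehyde)
Product: 7 (3S,4E)-3-[(3-methoxynonadec-1-en-3-yl)peroxy]hex-4-enal, both epimers at the peroxyketal carbon
Conditions: (S)-2-[diphenyl(trimethylsilyloxy)methyl]pyrrolidine (20 mol %), PhCO2H (20 mol %), 6 (1.5 equiv), toluene, 0 °C
Reagents that add atoms: none
Why: Iminium-catalysed asymmetric peroxidation of an enal (oxa-Michael addition of an α-methoxy hydroperoxide): the hydroperoxide should add to the β-carbon of the E-iminium ion anti to the CPh2OSiMe3 group of the (S)-catalyst, which sets 3S, while the acid co-catalyst protonates the enamine before epoxide closure and the more charged β-position should win over the δ-position; racemic 5 is consumed completely, so both ketal epimers are carried on.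

Step 4
Reactants: 7 (3S,4E)-3-[(3-methoxynonadec-1-en-3-yl)peroxy]hex-4-enal
Product: 9 methyl (3S,4E)-3-[(3-methoxynonadec-1-en-3-yl)peroxy]hex-4-enoate, via carboxylic acid 8 (not isolated)
Conditions: NaClO2, NaH2PO4, 2-methyl-2-butene, t-BuOH/H2O, 0 °C; extractive work-up; then TMSCHN2, PhMe/MeOH, 0 °C
Reagents that add atoms: sodium chlorite, [Na+].[O-]Cl=O; trimethylsilyldiazomethane, C[Si](C)(C)C=[N+]=[N-]
Why: Pinnick oxidation followed by diazoalkane esterification of the crude acid, both non-basic, so that the β-peroxy carbonyl compound cannot undergo retro-Michael loss of hydroperoxide or Kornblum–DeLaMare fragmentation, and the alkenes, the O–O bond and C3 stay untouched.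

Step 5
Reactants: 9 methyl (3S,4E)-3-[(3-methoxynonadec-1-en-3-yl)peroxy]hex-4-enoate
Product: 11 6-epi-chondrillin, via C6-epimeric dioxine mixture 10 (not isolated)
Conditions: second-generation Hoveyda–Grubbs catalyst RuCl2(H2IMes)(=CH–C6H4-2-OiPr) (5 mol %), CH2Cl2 (5 mM), 40 °C; then MeOH, CSA (10 mol %), rt
Reagents that add atoms: methanol, CO (its methoxy group exchanges with the one at C6)
Why: The ruthenium alkylidene is taken up by one alkene of 9, adds intramolecularly to the other to give a ruthenacyclobutane, and cycloreversion releases propene and leaves the C4=C5 bond, so the 1,2-dioxine forms with the O–O bond already in place. The closest known reactions are ring-closing metathesis of dienes tethered through an allylic O,O-acetal carbon to 2-alkoxy-3,6-dihydro-2H-pyrans and olefin metathesis in the presence of dialkyl peroxides. The six-membered ring is closed by ring-closing metathesis (carbene–alkene [2+2], then retro-[2+2]); the ring allows only the cis alkene, and geminal substitution at C6 favours the folded conformer (Thorpe–Ingold effect). Metathesis creates no stereocentre and leaves C3 untouched; CSA in methanol then equilibrates C6 by reversible loss of methanol or ring–chain opening, and thermodynamic control should favour 11, whose half-chair has the C6–OMe bond pseudoaxial (anomeric stabilisation by an O1 lone pair) and both the hexadecyl chain and the C3 side chain pseudoequatorial, which is the cis OMe/CH2CO2Me relationship of (3S,6S). The step needs carbene turnover to outrun ruthenium-induced O–O cleavage and oligomerisation, which the phosphine-free catalyst, high dilution, the absence of O–H groups and the short peroxide tether should secure. Any (3S,6R) epimer left at equilibrium should be separable and can be returned to the same acidic methanol.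

Compound list
1 | methoxyallene (1-methoxypropa-1,2-diene) | COC=C=C | starting material
2 | 1-iodohexadecane | CCCCCCCCCCCCCCCCI | starting material
3 | 1-lithio-1-methoxyallene | [Li]C(OC)=C=C | intermediate (not isolated)
4 | 3-methoxynonadeca-1,2-diene | C=C=C(OC)CCCCCCCCCCCCCCCC | intermediate
5 | rac-3-hydroperoxy-3-methoxynonadec-1-ene | C=CC(OC)(OO)CCCCCCCCCCCCCCCC | intermediate
6 | (2E,4E)-hexa-2,4-dienal (sorbaldehyde) | C/C=C/C=C/C=O | starting material
7 | (3S,4E)-3-[(3-methoxynonadec-1-en-3-yl)peroxy]hex-4-enal, both ketal epimers | C/C=C/[C@H](CC=O)OOC(OC)(C=C)CCCCCCCCCCCCCCCC | intermediate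
8 | (3S,4E)-3-[(3-methoxynonadec-1-en-3-yl)peroxy]hex-4-enoic acid, both ketal epimers | C/C=C/[C@H](CC(=O)O)OOC(OC)(C=C)CCCCCCCCCCCCCCCC | intermediate (not isolated)
9 | methyl (3S,4E)-3-[(3-methoxynonadec-1-en-3-yl)peroxy]hex-4-enoate, both ketal epimers | C/C=C/[C@H](CC(=O)OC)OOC(OC)(C=C)CCCCCCCCCCCCCCCC | intermediate
10 | methyl 2-[(3S)-6-hexadecyl-6-methoxy-3,6-dihydro-1,2-dioxin-3-yl]acetate, mixture of C6 epimers | CCCCCCCCCCCCCCCCC1(OC)C=C[C@H](CC(=O)OC)OO1 | intermediate (not isolated)
11 | 6-epi-chondrillin, methyl 2-[(3S,6S)-6-hexadecyl-6-methoxy-3,6-dihydro-1,2-dioxin-3-yl]acetate | CCCCCCCCCCCCCCCC[C@@]1(OC)C=C[C@H](CC(=O)OC)OO1 | target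

Total step count: 5. Longest linear sequence: 5 steps (1 → 4 → 5 → 7 → 9 → 11).

Steps most likely to fail

Step 3. The hindered, racemic hydroperoxide 5 may add too slowly, so that loss of methanol from 5, attack at the δ-carbon of the dienyl iminium ion or epoxide closure of the enamine take over, and mismatched pairing with the catalyst may erode facial selectivity. The fallback forms the C3–O bond first with a small achiral hydroperoxide and the C6–O bond last; it sets out from 6. Hydroperoxy(methoxy)diphenylmethane F1 is made from benzophenone dimethyl ketal, ethereal H2O2 and catalytic CSA. It is added to 6 under the step 3 conditions to give (3S,4E)-3-{[methoxy(diphenyl)methyl]peroxy}hex-4-enal F2. The step 4 conditions give methyl (3S,4E)-3-{[methoxy(diphenyl)methyl]peroxy}hex-4-enoate F3. AcOH/THF/H2O at rt cleaves the perketal to methyl (3S,4E)-3-hydroperoxyhex-4-enoate F4. F4 is then added to allene 4 (CSA 1 mol %, CH2Cl2, −20 °C), which is the step 2 reaction with an alkyl hydroperoxide in place of H2O2, and the route is rejoined at 9.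

Step 5. Initiation at the internal propenyl group and at the vinyl group on the fully substituted C6 may be slow enough that ruthenium-mediated cleavage of the O–O bond and catalyst decay overtake ring closure. The fallback is ruthenium-free and closes the ring at O1–C6 by hemiketalisation of a Z-γ-hydroperoxy enone; it sets out from 6.
- 2-Hydroperoxy-2-methoxypropane F5 (ozonolysis of 2,3-dimethylbut-2-ene in CH2Cl2/MeOH) is added to 6 under the step 3 conditions to give (3S,4E)-3-[(2-methoxypropan-2-yl)peroxy]hex-4-enal F6.
- The step 4 conditions give methyl (3S,4E)-3-[(2-methoxypropan-2-yl)peroxy]hex-4-enoate F7.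
- Ozonolysis (O3, CH2Cl2, −78 °C; Me2S) removes the propenyl terminus and gives methyl (3S)-3-[(2-methoxypropan-2-yl)peroxy]-4-oxobutanoate F8.
- Wittig reaction of F8 with (2-oxooctadecylidene)triphenylphosphorane F9 (from methyl heptadecanoate and Ph3P=CH2) gives methyl (3S,4E)-3-[(2-methoxypropan-2-yl)peroxy]-6-oxodocos-4-enoate F10.
- AcOH/THF/H2O frees methyl (3S,4E)-3-hydroperoxy-6-oxodocos-4-enoate F11.
- Irradiation at 350 nm interconverts the E and Z enones, and the Z isomer should be drained as methyl 2-[(3S)-6-hexadecyl-6-hydroxy-3,6-dihydro-1,2-dioxin-3-yl]acetate F12.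
- MeOH/CSA converts F12 into 10, which the same conditions equilibrate to 11 as in step 5.

Step 2. The first-formed hydroperoxide may add to a second molecule of allene, the cation may be captured at its terminal carbon after rotation, or traces of water may hydrolyse the allene to the vinyl ketone. The fallback replaces direct addition by ketal exchange under thermodynamic control; it sets out from 4. MeOH with catalytic PPTS at 0 °C gives 3,3-dimethoxynonadec-1-ene F13, which is purified. F13 is then equilibrated with a large excess of ethereal H2O2 and catalytic CSA to exchange one methoxy group for OOH, rejoining the route at 5.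

Further compounds
F1 | step 3 | hydroperoxy(methoxy)diphenylmethane | COC(OO)(c1ccccc1)c1ccccc1
F2 | step 3 | (3S,4E)-3-{[methoxy(diphenyl)methyl]peroxy}hex-4-enal | C/C=C/[C@H](CC=O)OOC(OC)(c1ccccc1)c1ccccc1
F3 | step 3 | methyl (3S,4E)-3-{[methoxy(diphenyl)methyl]peroxy}hex-4-enoate | C/C=C/[C@H](CC(=O)OC)OOC(OC)(c1ccccc1)c1ccccc1
F4 | step 3 | methyl (3S,4E)-3-hydroperoxyhex-4-enoate | C/C=C/[C@H](CC(=O)OC)OO
F5 | step 5 | 2-hydroperoxy-2-methoxypropane | COC(C)(C)OO
F6 | step 5 | (3S,4E)-3-[(2-methoxypropan-2-yl)peroxy]hex-4-enal | C/C=C/[C@H](CC=O)OOC(C)(C)OC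
F7 | step 5 | methyl (3S,4E)-3-[(2-methoxypropan-2-yl)peroxy]hex-4-enoate | C/C=C/[C@H](CC(=O)OC)OOC(C)(C)OC
F8 | step 5 | methyl (3S)-3-[(2-methoxypropan-2-yl)peroxy]-4-oxobutanoate | O=C[C@H](CC(=O)OC)OOC(C)(C)OC
F9 | step 5 | (2-oxooctadecylidene)triphenylphosphorane | CCCCCCCCCCCCCCCCC(=O)C=P(c1ccccc1)(c1ccccc1)c1ccccc1
F10 | step 5 | methyl (3S,4E)-3-[(2-methoxypropan-2-yl)peroxy]-6-oxodocos-4-enoate | CCCCCCCCCCCCCCCCC(=O)/C=C/[C@H](CC(=O)OC)OOC(C)(C)OC
F11 | step 5 | methyl (3S,4E)-3-hydroperoxy-6-oxodocos-4-enoate | CCCCCCCCCCCCCCCCC(=O)/C=C/[C@H](CC(=O)OC)OO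
F12 | step 5 | methyl 2-[(3S)-6-hexadecyl-6-hydroxy-3,6-dihydro-1,2-dioxin-3-yl]acetate, both C6 epimers | CCCCCCCCCCCCCCCCC1(O)C=C[C@H](CC(=O)OC)OO1
F13 | step 2 | 3,3-dimethoxynonadec-1-ene | C=CC(OC)(OC)CCCCCCCCCCCCCCCC
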